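**Strategy.** Everything rests on opening ring C (the pyranone) at C4'–C5' and O1'–C2'. The fragment O1'–C6'(Et)–C5'(Me) is recognised as symmetric 3-pentanone, and C2'–C3'–C4' as a malonic acid whose central carbon C3' is already joined through the CH2 bridge to C7 of ring A. In a single operation the silyl enol ether of 3-pentanone is acylated by the malonyl dichloride at carbon and then at oxygen, so ring C is built last, directly on the complete, enantiopure ring A/B part. The precursor 21 is that dichloride with both phenols as TBS ethers, the (R)-isopropenyl dihydrofuran and the (R)-2-methylbutanoyl group in place.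

Key step: step 14

Remark: ring A is the benzene ring, ring B the dihydrofuran and ring C the pyranone (primed locants); TBS is tert-butyldimethylsilyl; 23 is drawn as the Z isomer that should predominate, either geometry being usable; the extra sp3 centres of 19 and 24 are mixtures that are erased later; the L-fructose-derived Shi ketone is taken to be purchasable.

**Route**

Step 1
Reactants: 1 phloroglucinol; 2 (R)-2-methylbutanoic acid
Product: 4 (2R)-2-methyl-1-(2,4,6-trihydroxyphenyl)butan-1-one, via (R)-2-methylbutanoyl chloride 3 (not isolated)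
Conditions: (COCl)2, DMF (cat.), CH2Cl2, 0 °C → rt; then 1, AlCl3, PhNO2/CH2Cl2, 0 °C → rt; aq. HCl
Reagents that add atoms: none
Why: Friedel–Crafts acylation of the threefold activated arene should stop after one acyl group because the new ketone deactivates the ring, and since the acid chloride is made and used without base the α-stereocentre brought in by 2 should be kept.

Step 2
Reactants: 4 (2R)-2-methyl-1-(2,4,6-trihydroxyphenyl)butan-1-one; 5 prenyl bromide (1-bromo-3-methylbut-2-ene)
Product: 6 (2R)-2-methyl-1-[2,4,6-trihydroxy-3-(3-methylbut-2-en-1-yl)phenyl]butan-1-one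
Conditions: 5 (1 equiv), KOH (aq.), 0 °C
Reagents that add atoms: none
Why: C-alkylation of the ambident phloroglucinolate in water, where hydrogen bonding to oxygen favours attack through carbon, should put one prenyl group on one of the two equivalent free ring positions, the single equivalent of bromide limiting over-alkylation.

Step 3
Reactants: 6 (2R)-2-methyl-1-[2,4,6-trihydroxy-3-(3-methylbut-2-en-1-yl)phenyl]butan-1-one
Product: 7 (2R)-1-[2,6-dihydroxy-3-(3-methylbut-2-en-1-yl)-4-(prop-2-en-1-yloxy)phenyl]-2-methylbutan-1-one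
Conditions: allyl alcohol, PPh3, diisopropyl azodicarboxylate, THF, 0 °C → rt
Reagents that add atoms: allyl alcohol, C=CCO
Why: Mitsunobu etherification should select the most acidic and only non-chelated hydroxyl, the one para to the ketone, so that this oxygen alone is marked for the later closure of ring B.

Step 4
Reactants: 7 (2R)-1-[2,6-dihydroxy-3-(3-methylbut-2-en-1-yl)-4-(prop-2-en-1-yloxy)phenyl]-2-methylbutan-1-one
Product: 8 (2R)-1-[2,6-bis(tert-butyldimethylsilyloxy)-3-(3-methylbut-2-en-1-yl)-4-(prop-2-en-1-yloxy)phenyl]-2-methylbutan-1-one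
Conditions: TBSOTf, 2,6-lutidine, CH2Cl2, −78 → 0 °C
Reagents that add atoms: tert-butyldimethylsilyl trifluoromethanesulfonate, CC(C)(C)[Si](C)(C)OS(=O)(=O)C(F)(F)F
Why: Silylation with the triflate should overcome the chelation of both ortho phenols, which are thereby kept out of the oxidation, the ring closure and the dehydration that follow, while the hindered weak base should not enolise the twisted aryl ketone.

Step 5
Reactants: 8 (2R)-1-[2,6-bis(tert-butyldimethylsilyloxy)-3-(3-methylbut-2-en-1-yl)-4-(prop-2-en-1-yloxy)phenyl]-2-methylbutan-1-one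
Product: 9 (2R)-1-[2,6-bis(tert-butyldimethylsilyloxy)-3-{[(2S)-3,3-dimethyloxiran-2-yl]methyl}-4-(prop-2-en-1-yloxy)phenyl]-2-methylbutan-1-one
Conditions: L-fructose-derived Shi ketone (30 mol%), KHSO5 (as 2KHSO5·KHSO4·K2SO4), K2CO3, Bu4NHSO4, MeCN/CH2(OMe)2/aq. Na2B4O7 buffer, 0 °C
Reagents that add atoms: potassium peroxymonosulfate, [K+].[O-]S(=O)(=O)OO
Why: In this Shi epoxidation the chiral dioxirane should attack the trisubstituted prenyl alkene through the spiro transition state much faster than the monosubstituted allyl ether, and because the D-fructose ketone gives (R)-epoxides from prenyl arenes its enantiomer is expected to set the (S) centre.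

Step 6
Reactants: 9 (2R)-1-[2,6-bis(tert-butyldimethylsilyloxy)-3-{[(2S)-3,3-dimethyloxiran-2-yl]methyl}-4-(prop-2-en-1-yloxy)phenyl]-2-methylbutan-1-one
Product: 11 (2R)-1-[(2R)-4,6-bis(tert-butyldimethylsilyloxy)-2-(2-hydroxypropan-2-yl)-2,3-dihydro-1-benzofuran-5-yl]-2-methylbutan-1-one, via phenol epoxide 10 (not isolated)
Conditions: Pd(PPh3)4 (5 mol%), morpholine, THF, rt → 40 °C
Reagents that add atoms: none
Why: Zerovalent palladium should ionise the allyl aryl ether (Tsuji–Trost deallylation, morpholine taking the allyl group), and the freed para phenoxide, the only free phenol, should open the epoxide at its secondary carbon by 5-exo-tet attack with inversion, which turns the (S) epoxide carbon into the (R)-configured C2 of ring B.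

Step 7
Reactants: 11 (2R)-1-[(2R)-4,6-bis(tert-butyldimethylsilyloxy)-2-(2-hydroxypropan-2-yl)-2,3-dihydro-1-benzofuran-5-yl]-2-methylbutan-1-one
Product: 13 (2R)-1-[(2R)-4,6-dihydroxy-2-(prop-1-en-2-yl)-2,3-dihydro-1-benzofuran-5-yl]-2-methylbutan-1-one, via bis-silyl alkene 12 (not isolated)
Conditions: Burgess reagent, toluene, 60 °C; then Bu4NF, THF, 0 °C
Reagents that add atoms: none
Why: Burgess dehydration (syn elimination from the sulfamate ester) should take one of the six methyl hydrogens in preference to the single hindered ring C2–H and so give the isopropenyl group with C2 untouched, the phenols being masked during this step and then freed by fluoride for the ring substitution that follows.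

Step 8
Reactants: 13 (2R)-1-[(2R)-4,6-dihydroxy-2-(prop-1-en-2-yl)-2,3-dihydro-1-benzofuran-5-yl]-2-methylbutan-1-one
Product: 14 (2R)-4,6-dihydroxy-5-[(2R)-2-methylbutanoyl]-2-(prop-1-en-2-yl)-2,3-dihydro-1-benzofuran-7-carbaldehyde
Conditions: POCl3, DMF, MeCN, 0 °C → rt; then aq. NaOAc
Reagents that add atoms: N,N-dimethylformamide, CN(C)C=O; water, O
Why: Vilsmeier–Haack formylation should occur at C7, the only free position of ring A and activated by three oxygen substituents (two ortho, one para), while the weak chloroiminium electrophile and the buffered hydrolysis should leave the isopropenyl group alone.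

Step 9
Reactants: 14 (2R)-4,6-dihydroxy-5-[(2R)-2-methylbutanoyl]-2-(prop-1-en-2-yl)-2,3-dihydro-1-benzofuran-7-carbaldehyde
Product: 15 (2R)-4,6-bis(tert-butyldimethylsilyloxy)-5-[(2R)-2-methylbutanoyl]-2-(prop-1-en-2-yl)-2,3-dihydro-1-benzofuran-7-carbaldehyde
Conditions: TBSOTf, 2,6-lutidine, CH2Cl2, −78 → 0 °C
Reagents that add atoms: tert-butyldimethylsilyl trifluoromethanesulfonate, CC(C)(C)[Si](C)(C)OS(=O)(=O)C(F)(F)F
Why: Silylation of both chelated phenols removes the ortho hydroxyl that would otherwise lactonise onto the malonyl unit built next (coumarin or dihydrocoumarin formation) and gives the protection carried through the key step.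

Step 10
Reactants: 15 (2R)-4,6-bis(tert-butyldimethylsilyloxy)-5-[(2R)-2-methylbutanoyl]-2-(prop-1-en-2-yl)-2,3-dihydro-1-benzofuran-7-carbaldehyde; 16 Meldrum's acid
Product: 18 5-{[(2R)-4,6-bis(tert-butyldimethylsilyloxy)-5-[(2R)-2-methylbutanoyl]-2-(prop-1-en-2-yl)-2,3-dihydro-1-benzofuran-7-yl]methyl}-2,2-dimethyl-1,3-dioxane-4,6-dione, via arylidene Meldrum's acid 17 (not isolated)
Conditions: Hantzsch ester (diethyl 2,6-dimethyl-1,4-dihydropyridine-3,5-dicarboxylate), L-proline (20 mol%), CH2Cl2, rt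
Reagents that add atoms: none
Why: In this reductive Knoevenagel reaction proline-catalysed condensation with the very acidic Meldrum's acid should give the arylidene derivative, a strong hydride acceptor that the Hantzsch ester reduces at once by conjugate hydride transfer, so the bridge carbon is attached to one malonyl carbon only.

Step 11
Reactants: 18 5-{[(2R)-4,6-bis(tert-butyldimethylsilyloxy)-5-[(2R)-2-methylbutanoyl]-2-(prop-1-en-2-yl)-2,3-dihydro-1-benzofuran-7-yl]methyl}-2,2-dimethyl-1,3-dioxane-4,6-dione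
Product: 19 3-tert-butoxy-2-{[(2R)-4,6-bis(tert-butyldimethylsilyloxy)-5-[(2R)-2-methylbutanoyl]-2-(prop-1-en-2-yl)-2,3-dihydro-1-benzofuran-7-yl]methyl}-3-oxopropanoic acid
Conditions: t-BuOH, 80 °C
Reagents that add atoms: tert-butanol, CC(C)(C)O
Why: Thermal alcoholysis of the monosubstituted Meldrum's acid should open the acylal with loss of acetone to the malonic half ester under neutral conditions that the aryl silyl ethers and the alkene tolerate, the new malonyl centre forming as an inconsequential mixture.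

Step 12
Reactants: 19 3-tert-butoxy-2-{[(2R)-4,6-bis(tert-butyldimethylsilyloxy)-5-[(2R)-2-methylbutanoyl]-2-(prop-1-en-2-yl)-2,3-dihydro-1-benzofuran-7-yl]methyl}-3-oxopropanoic acid
Product: 21 2-{[(2R)-4,6-bis(tert-butyldimethylsilyloxy)-5-[(2R)-2-methylbutanoyl]-2-(prop-1-en-2-yl)-2,3-dihydro-1-benzofuran-7-yl]methyl}propanedioyl dichloride, via bis(trimethylsilyl) malonate 20 (not isolated)
Conditions: Me3SiOTf, 2,6-lutidine, CH2Cl2, 0 °C → rt; evaporate, pentane, filter; then (COCl)2, DMF (cat.), CH2Cl2, 0 °C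
Reagents that add atoms: oxalyl chloride, ClC(=O)C(=O)Cl
Why: The silyl triflate should convert the acid and, with loss of isobutene, the tert-butyl ester into trimethylsilyl esters, which the chloroiminium reagent from oxalyl chloride and DMF turns into acyl chlorides with release of Me3SiCl in place of HCl, so neither the isopropenyl group nor the aryl silyl ethers meet free acid.

Step 13
Reactants: 22 pentan-3-one
Product: 23 (Z)-trimethyl(pent-2-en-3-yloxy)silane
Conditions: Me3SiCl, NaI, Et3N, MeCN, rt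
Reagents that add atoms: chlorotrimethylsilane, C[Si](C)(C)Cl
Why: O-silylation of the symmetric ketone by Me3SiI formed in the flask, under equilibrating conditions, should give the one possible constitutional enol ether, mainly as the Z isomer.

Step 14
Reactants: 21 2-{[(2R)-4,6-bis(tert-butyldimethylsilyloxy)-5-[(2R)-2-methylbutanoyl]-2-(prop-1-en-2-yl)-2,3-dihydro-1-benzofuran-7-yl]methyl}propanedioyl dichloride; 23 (Z)-trimethyl(pent-2-en-3-yloxy)silane
Product: 25 (2R)-1-[(2R)-4,6-bis(tert-butyldimethylsilyloxy)-7-[(6-ethyl-4-hydroxy-5-methyl-2-oxo-2H-pyran-3-yl)methyl]-2-(prop-1-en-2-yl)-2,3-dihydro-1-benzofuran-5-yl]-2-methylbutan-1-one, via diketo acid chloride 24 (not isolated)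
Conditions: 23 (2.5 equiv), Et2O, −78 °C → rt
Reagents that add atoms: none
Why: One acyl chloride of 21 (or the chlorocarbonyl ketene that arises from it by loss of HCl) should be attacked by the nucleophilic carbon of 23, which forms C4'–C5' and expels Me3SiCl to give diketone 24. Diketone 24 then enolises toward C6', this enol oxygen displaces chloride from the remaining acyl chloride to form O1'–C2', and a proton shift delivers the 4-hydroxy-2-pyranone. The closest known reaction type is the acylation of ketone silyl enol ethers with malonyl dichlorides to give 4-hydroxy-2H-pyran-2-ones, here used on a more functionalised dichloride. Ring C closes by a 6-exo-trig addition–elimination of the enol oxygen at the acyl chloride carbon. No stereocentre is created, because the sp3 centres at C3' and C5' of 24 become sp2, and the two existing centres lie away from the reacting sites. The step needs acylation at carbon before oxygen and only once per acyl chloride: silyl enol ethers are carbon nucleophiles toward acyl chlorides, the first bond places the second acyl chloride within reach of the C6' enol oxygen, symmetric 3-pentanone allows one enol and one ring orientation only, both phenols are capped, and the second equivalent of 23 takes up the HCl that could otherwise add to the isopropenyl group.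

Step 15
Reactants: 25 (2R)-1-[(2R)-4,6-bis(tert-butyldimethylsilyloxy)-7-[(6-ethyl-4-hydroxy-5-methyl-2-oxo-2H-pyran-3-yl)methyl]-2-(prop-1-en-2-yl)-2,3-dihydro-1-benzofuran-5-yl]-2-methylbutan-1-one
Product: 26 (2R)-1-[(2R)-7-[(6-ethyl-4-hydroxy-5-methyl-2-oxo-2H-pyran-3-yl)methyl]-4,6-dihydroxy-2-(prop-1-en-2-yl)-2,3-dihydro-1-benzofuran-5-yl]-2-methylbutan-1-one
Conditions: Bu4NF, AcOH (1:1), THF, 0 °C
Reagents that add atoms: none
Why: Buffered fluoride desilylation should cleave both aryl silyl ethers, driven by the Si–F bond and the good phenoxide leaving groups, without touching the isopropenyl group, the pyranone or either stereocentre.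

**Compound list**

1 | phloroglucinol | Oc1cc(O)cc(O)c1 | starting material
2 | (R)-2-methylbutanoic acid | OC(=O)[C@H](C)CC | starting material
3 | (R)-2-methylbutanoyl chloride | ClC(=O)[C@H](C)CC | intermediate
4 | (2R)-2-methyl-1-(2,4,6-trihydroxyphenyl)butan-1-one | O=C([C@H](C)CC)c1c(O)cc(O)cc1O | intermediate
5 | prenyl bromide (1-bromo-3-methylbut-2-ene) | CC(C)=CCBr | starting material
6 | (2R)-2-methyl-1-[2,4,6-trihydroxy-3-(3-methylbut-2-en-1-yl)phenyl]butan-1-one | O=C([C@H](C)CC)c1c(O)cc(O)c(CC=C(C)C)c1O | intermediate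
7 | (2R)-1-[2,6-dihydroxy-3-(3-methylbut-2-en-1-yl)-4-(prop-2-en-1-yloxy)phenyl]-2-methylbutan-1-one | O=C([C@H](C)CC)c1c(O)cc(OCC=C)c(CC=C(C)C)c1O | intermediate
8 | (2R)-1-[2,6-bis(tert-butyldimethylsilyloxy)-3-(3-methylbut-2-en-1-yl)-4-(prop-2-en-1-yloxy)phenyl]-2-methylbutan-1-one | O=C([C@H](C)CC)c1c(O[Si](C)(C)C(C)(C)C)cc(OCC=C)c(CC=C(C)C)c1O[Si](C)(C)C(C)(C)C | intermediate
9 | (2R)-1-[2,6-bis(tert-butyldimethylsilyloxy)-3-{[(2S)-3,3-dimethyloxiran-2-yl]methyl}-4-(prop-2-en-1-yloxy)phenyl]-2-methylbutan-1-one | O=C([C@H](C)CC)c1c(O[Si](C)(C)C(C)(C)C)cc(OCC=C)c(C[C@@H]2OC2(C)C)c1O[Si](C)(C)C(C)(C)C | intermediate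
10 | (2R)-1-[2,6-bis(tert-butyldimethylsilyloxy)-3-{[(2S)-3,3-dimethyloxiran-2-yl]methyl}-4-hydroxyphenyl]-2-methylbutan-1-one | O=C([C@H](C)CC)c1c(O[Si](C)(C)C(C)(C)C)cc(O)c(C[C@@H]2OC2(C)C)c1O[Si](C)(C)C(C)(C)C | intermediate
11 | (2R)-1-[(2R)-4,6-bis(tert-butyldimethylsilyloxy)-2-(2-hydroxypropan-2-yl)-2,3-dihydro-1-benzofuran-5-yl]-2-methylbutan-1-one | CC(C)(O)[C@H]1Cc2c(O[Si](C)(C)C(C)(C)C)c(C(=O)[C@H](C)CC)c(O[Si](C)(C)C(C)(C)C)cc2O1 | intermediate
12 | (2R)-1-[(2R)-4,6-bis(tert-butyldimethylsilyloxy)-2-(prop-1-en-2-yl)-2,3-dihydro-1-benzofuran-5-yl]-2-methylbutan-1-one | C=C(C)[C@H]1Cc2c(O[Si](C)(C)C(C)(C)C)c(C(=O)[C@H](C)CC)c(O[Si](C)(C)C(C)(C)C)cc2O1 | intermediate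
13 | (2R)-1-[(2R)-4,6-dihydroxy-2-(prop-1-en-2-yl)-2,3-dihydro-1-benzofuran-5-yl]-2-methylbutan-1-one | C=C(C)[C@H]1Cc2c(O)c(C(=O)[C@H](C)CC)c(O)cc2O1 | intermediate
14 | (2R)-4,6-dihydroxy-5-[(2R)-2-methylbutanoyl]-2-(prop-1-en-2-yl)-2,3-dihydro-1-benzofuran-7-carbaldehyde | C=C(C)[C@H]1Cc2c(O)c(C(=O)[C@H](C)CC)c(O)c(C=O)c2O1 | intermediate
15 | (2R)-4,6-bis(tert-butyldimethylsilyloxy)-5-[(2R)-2-methylbutanoyl]-2-(prop-1-en-2-yl)-2,3-dihydro-1-benzofuran-7-carbaldehyde | C=C(C)[C@H]1Cc2c(O[Si](C)(C)C(C)(C)C)c(C(=O)[C@H](C)CC)c(O[Si](C)(C)C(C)(C)C)c(C=O)c2O1 | intermediate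
16 | Meldrum's acid (2,2-dimethyl-1,3-dioxane-4,6-dione) | CC1(C)OC(=O)CC(=O)O1 | starting material
17 | 5-{[(2R)-4,6-bis(tert-butyldimethylsilyloxy)-5-[(2R)-2-methylbutanoyl]-2-(prop-1-en-2-yl)-2,3-dihydro-1-benzofuran-7-yl]methylidene}-2,2-dimethyl-1,3-dioxane-4,6-dione | C=C(C)[C@H]1Cc2c(O[Si](C)(C)C(C)(C)C)c(C(=O)[C@H](C)CC)c(O[Si](C)(C)C(C)(C)C)c(C=C3C(=O)OC(C)(C)OC3=O)c2O1 | intermediate
18 | 5-{[(2R)-4,6-bis(tert-butyldimethylsilyloxy)-5-[(2R)-2-methylbutanoyl]-2-(prop-1-en-2-yl)-2,3-dihydro-1-benzofuran-7-yl]methyl}-2,2-dimethyl-1,3-dioxane-4,6-dione | C=C(C)[C@H]1Cc2c(O[Si](C)(C)C(C)(C)C)c(C(=O)[C@H](C)CC)c(O[Si](C)(C)C(C)(C)C)c(CC3C(=O)OC(C)(C)OC3=O)c2O1 | intermediate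
19 | 3-tert-butoxy-2-{[(2R)-4,6-bis(tert-butyldimethylsilyloxy)-5-[(2R)-2-methylbutanoyl]-2-(prop-1-en-2-yl)-2,3-dihydro-1-benzofuran-7-yl]methyl}-3-oxopropanoic acid (both epimers at the malonyl carbon) | C=C(C)[C@H]1Cc2c(O[Si](C)(C)C(C)(C)C)c(C(=O)[C@H](C)CC)c(O[Si](C)(C)C(C)(C)C)c(CC(C(=O)O)C(=O)OC(C)(C)C)c2O1 | intermediate
20 | bis(trimethylsilyl) 2-{[(2R)-4,6-bis(tert-butyldimethylsilyloxy)-5-[(2R)-2-methylbutanoyl]-2-(prop-1-en-2-yl)-2,3-dihydro-1-benzofuran-7-yl]methyl}propanedioate | C=C(C)[C@H]1Cc2c(O[Si](C)(C)C(C)(C)C)c(C(=O)[C@H](C)CC)c(O[Si](C)(C)C(C)(C)C)c(CC(C(=O)O[Si](C)(C)C)C(=O)O[Si](C)(C)C)c2O1 | intermediate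
21 | 2-{[(2R)-4,6-bis(tert-butyldimethylsilyloxy)-5-[(2R)-2-methylbutanoyl]-2-(prop-1-en-2-yl)-2,3-dihydro-1-benzofuran-7-yl]methyl}propanedioyl dichloride | C=C(C)[C@H]1Cc2c(O[Si](C)(C)C(C)(C)C)c(C(=O)[C@H](C)CC)c(O[Si](C)(C)C(C)(C)C)c(CC(C(=O)Cl)C(=O)Cl)c2O1 | intermediate
22 | pentan-3-one | CCC(=O)CC | starting material
23 | (Z)-trimethyl(pent-2-en-3-yloxy)silane | C/C=C(/CC)O[Si](C)(C)C | intermediate
24 | 2-{[(2R)-4,6-bis(tert-butyldimethylsilyloxy)-5-[(2R)-2-methylbutanoyl]-2-(prop-1-en-2-yl)-2,3-dihydro-1-benzofuran-7-yl]methyl}-4-methyl-3,5-dioxoheptanoyl chloride (mixture at the two new centres) | C=C(C)[C@H]1Cc2c(O[Si](C)(C)C(C)(C)C)c(C(=O)[C@H](C)CC)c(O[Si](C)(C)C(C)(C)C)c(CC(C(=O)Cl)C(=O)C(C)C(=O)CC)c2O1 | intermediate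
25 | (2R)-1-[(2R)-4,6-bis(tert-butyldimethylsilyloxy)-7-[(6-ethyl-4-hydroxy-5-methyl-2-oxo-2H-pyran-3-yl)methyl]-2-(prop-1-en-2-yl)-2,3-dihydro-1-benzofuran-5-yl]-2-methylbutan-1-one | C=C(C)[C@H]1Cc2c(O[Si](C)(C)C(C)(C)C)c(C(=O)[C@H](C)CC)c(O[Si](C)(C)C(C)(C)C)c(Cc3c(O)c(C)c(CC)oc3=O)c2O1 | intermediate
26 | (2R)-1-[(2R)-7-[(6-ethyl-4-hydroxy-5-methyl-2-oxo-2H-pyran-3-yl)methyl]-4,6-dihydroxy-2-(prop-1-en-2-yl)-2,3-dihydro-1-benzofuran-5-yl]-2-methylbutan-1-one | C=C(C)[C@H]1Cc2c(O)c(C(=O)[C@H](C)CC)c(O)c(Cc3c(O)c(C)c(CC)oc3=O)c2O1 | target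

**Count and risk**

Total step count: 15. Longest linear sequence: 14 steps (steps 1 to 12, then 14 and 15).

Steps most likely to fail:

Step 14. The enol ether may be acylated at oxygen, the dichloride may lose HCl to a ketene that condenses with itself, or the acyl chloride may be captured by the neighbouring silyloxy oxygen with loss of the silyl group. The fallback makes ring C first and forms the bridge afterwards. Enol ether 23 and malonyl dichloride (ClC(=O)CC(=O)Cl) in Et2O at −78 °C → rt should give 6-ethyl-4-hydroxy-5-methyl-2H-pyran-2-one F1. Aldehyde 15, F1, Hantzsch ester and L-proline (cat.) in CH2Cl2 at rt should then give 25 by Knoevenagel condensation at C3' followed by conjugate hydride transfer, a known reductive alkylation of 4-hydroxy-2-pyranones. This fallback sets out from 15 and comes back to the route at 25.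

Step 12. The ester exchange may stay incomplete, the malonyl carbon may be silylated as well, or the dichloride may lose HCl before it is used. The fallback avoids the ester exchange. Meldrum's acid derivative 18 is opened with water in THF/H2O at 60 °C to 2-{[(2R)-4,6-bis(tert-butyldimethylsilyloxy)-5-[(2R)-2-methylbutanoyl]-2-(prop-1-en-2-yl)-2,3-dihydro-1-benzofuran-7-yl]methyl}propanedioic acid F2. F2 is then converted with 1-chloro-N,N,2-trimethylprop-1-en-1-amine (2.2 equiv) in CH2Cl2 at 0 °C into 21 under neutral conditions. This fallback sets out from 18 and comes back at 21.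

Step 7. The elimination may run toward the ring C2–H or through a cation, which would erase the C2 stereocentre or shift the double bond. The fallback forms the isopropenyl group before ring B is closed.
- Epoxide 9 is isomerised with Me3SiOTf and 2,6-lutidine, then 1,8-diazabicyclo[5.4.0]undec-7-ene, in toluene at −78 °C → rt. Ring opening toward the tertiary carbon and loss of a methyl proton should give (2R)-1-[2,6-bis(tert-butyldimethylsilyloxy)-3-[(2S)-3-methyl-2-(trimethylsilyloxy)but-3-en-1-yl]-4-(prop-2-en-1-yloxy)phenyl]-2-methylbutan-1-one F3, with the configuration at the oxygen-bearing carbon retained.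
- Citric acid in MeOH at 0 °C should free (2R)-1-[2,6-bis(tert-butyldimethylsilyloxy)-3-[(2S)-2-hydroxy-3-methylbut-3-en-1-yl]-4-(prop-2-en-1-yloxy)phenyl]-2-methylbutan-1-one F4.
- Pd(PPh3)4 and morpholine in THF should remove the allyl ether to give (2R)-1-[2,6-bis(tert-butyldimethylsilyloxy)-4-hydroxy-3-[(2S)-2-hydroxy-3-methylbut-3-en-1-yl]phenyl]-2-methylbutan-1-one F5.
- Mitsunobu cyclisation (PPh3, diisopropyl azodicarboxylate, THF, 0 °C) through the only free phenol should close ring B with inversion to 12.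

This fallback sets out from 9 and comes back at 12, which is then desilylated as in the second operation of step 7.

Further compounds

F1 | step 14 | 6-ethyl-4-hydroxy-5-methyl-2H-pyran-2-one | CCc1oc(=O)cc(O)c1C
F2 | step 12 | 2-{[(2R)-4,6-bis(tert-butyldimethylsilyloxy)-5-[(2R)-2-methylbutanoyl]-2-(prop-1-en-2-yl)-2,3-dihydro-1-benzofuran-7-yl]methyl}propanedioic acid | C=C(C)[C@H]1Cc2c(O[Si](C)(C)C(C)(C)C)c(C(=O)[C@H](C)CC)c(O[Si](C)(C)C(C)(C)C)c(CC(C(=O)O)C(=O)O)c2O1
F3 | step 7 | (2R)-1-[2,6-bis(tert-butyldimethylsilyloxy)-3-[(2S)-3-methyl-2-(trimethylsilyloxy)but-3-en-1-yl]-4-(prop-2-en-1-yloxy)phenyl]-2-methylbutan-1-one | O=C([C@H](C)CC)c1c(O[Si](C)(C)C(C)(C)C)cc(OCC=C)c(C[C@H](O[Si](C)(C)C)C(C)=C)c1O[Si](C)(C)C(C)(C)C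
F4 | step 7 | (2R)-1-[2,6-bis(tert-butyldimethylsilyloxy)-3-[(2S)-2-hydroxy-3-methylbut-3-en-1-yl]-4-(prop-2-en-1-yloxy)phenyl]-2-methylbutan-1-one | O=C([C@H](C)CC)c1c(O[Si](C)(C)C(C)(C)C)cc(OCC=C)c(C[C@H](O)C(C)=C)c1O[Si](C)(C)C(C)(C)C
F5 | step 7 | (2R)-1-[2,6-bis(tert-butyldimethylsilyloxy)-4-hydroxy-3-[(2S)-2-hydroxy-3-methylbut-3-en-1-yl]phenyl]-2-methylbutan-1-one | O=C([C@H](C)CC)c1c(O[Si](C)(C)C(C)(C)C)cc(O)c(C[C@H](O)C(C)=C)c1O[Si](C)(C)C(C)(C)C
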